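Larch ended with more target than alder, 25.6% against 4.0% at the last readings. Larch was also colder and held less second nucleophile. Substrate is consumed in these flasks and target appears. Ann watches the second nucleophile, Ben the temperature.

| setting | larch | alder | ochre | amber | green |
|---|---|---|---|---|---|
| substrate | 0.050 M | 0.050 M | 0.050 M | 0.050 M | 0.050 M |
| first nucleophile | 0.040 M | 0.040 M | 0.0400 M | 0.0400 M | 0.0400 M |
| second nucleophile | 0.020 M | 0.045 M | 0.0300 M | 0.0300 M | 0.0300 M |
| temperature | 15 °C | 35 °C | 20 °C | 35 °C | 50 °C |
| remark | run made earlier | run made earlier |  |  |  |
| time |  |  | 4.0 min | 4.0 min | 4.0 min |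

| run | time / min | target / % | substrate / % |
|---|---|---|---|
| larch | 1.33 | 9.9 | 40.4 |
| larch | 2.50 | 21.0 | 16.1 |
| larch | 4.00 | 25.5 | 7.2 |
| larch | 5.00 | 25.6 | 4.4 |
| alder | 0.200 | 0.5 | 39.1 |
| alder | 0.417 | 0 | 12.3 |
| alder | 1.00 | 1.0 | 1.2 |
| alder | 2.50 | 4.0 | 0 |

(readings scatter by 1 percentage point)

* the flask with the highest amount of target, in percent of the substrate charged ("all alike" if they lie within 1.5 percentage points) (ochre / amber / green / all alike)
* final target, as a percentage of the substrate charged, in ochre
* final target, as a percentage of the substrate charged, in amber
* final target, as a percentage of the substrate charged, in green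

Ann assumes that each second nucleophile captures one substrate's worth of material, which then can't become target. For the new flasks she reckons R = 40.0%, the room, the part of the substrate charge above the second nucleophile charge. Larch had R = 60.0% and alder R = 10.0%. The last readings give target shares of R of 0.427 in larch and 0.400 in alder. These are close, so Ann sees no role for temperature. The new flasks share one R, so she gives each 17.1% and names no leader.

Ben objects that the alder share rests on one reading. The scatter of a reading moves that share by 0.100. At 1.00 min, alder held 1.2% of substrate and 1.0% of target, a share of 0.100. Ben therefore reads the later gain as a slow route.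

His forecast names ochre as best, with 20% in ochre, 7% in amber and 8% in green. In his words: “The hot flasks are low, though the slow route could lift green somewhat”.

The simulation gives 15.4% in ochre, 6.88% in amber and 2.62% in green, so ochre leads. Green lies 5.4 percentage points below the forecast. It already shows 2.62% at 2.00 min and still 2.62% at 40.0 min.

    substrate → intermediate (k = 0.0200 s⁻¹, Ea = 71.0 kJ mol⁻¹)
    first nucleophile + intermediate ⇌ target (K = 20.0 M⁻¹, k = 720 M⁻¹ s⁻¹, Ea = 42.0 kJ mol⁻¹, ΔH = −63.0 kJ mol⁻¹)
    second nucleophile + intermediate → other capture product (k = 120 M⁻¹ s⁻¹, Ea = 47.0 kJ mol⁻¹)
    (constants at 20 °C)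

R survives as a balance in ochre. Other capture product is 60.0% in ochre, and second nucleophile, the limiting reagent of that capture, stands at 0%. Target, intermediate and substrate in ochre make 40.0%, against R of 40.0%. Ann's fixed share fails: target takes 0.385 of R in ochre, 0.172 in amber and 0.0655 in green. Her count holds up on a neighbour at ochre's temperature. The neighbour, ochre with 0.030 M of substrate, has R = 0%. It ends with 98.5% other capture product and 0.289% target.

The runs were generated by integration from invented constants.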